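**Plan**

1. Labdane numbering is used: ring A = C1–C5/C10, ring B = C5–C10; C4 bears CH3 and CO2H, C3 the OAc, C8 the =CH2, C9 the side chain, C10 the angular CH3. The last cuts take the three C=CH2 units (C8=C17, C13=C16, C14=C15) back to carbonyls and the C3 acetate back to a C3 ketone.
2. Core cut: C5–C10 together with C3–C4. Ring A, with quaternary C4 and C10 on either side of the C5–H fusion carbon, is the retron of a Diels–Alder reaction between a C10=C1–C2=C3(OR) diene and a C4=C5 tiglate. Ring B (C6–C9) is the tether, so an open-chain triene closes both rings in one operation.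
3. The triene is cut at C2=C3 (Wittig) and at O–C2/C8–C9 (asymmetric hetero-Diels–Alder). The resulting dihydropyran is a temporary ring that holds C10=C1 as Z and sets C9 and a temporary C8 carbinol. Its two achiral partners come from a cross-metathesis (C4=C5) and from an alkyne (hydrozirconation, Suzuki coupling).
4. Forward order: fragments, dihydropyran, ring-opened (Z,E)-dienyl ether, one-step closure of rings A and B, C3 inversion by oxidation/reduction, acetate, the three methylene groups, free acid.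
5. Stereochemistry: C9 from the chiral Cr catalyst. C10, C5 and C4 follow from C9 through the (Z)-diene (cis fusion enforced, A(1,3) strain fixes the face) and the (E)-enoate. C3 comes from substrate-controlled hydride reduction.

Key step: step 10

Remark: the target SMILES is read as a cis-fused decalin. H5, the C10 methyl, the C4 carboxyl and the C9 side chain lie on one face and the C3 acetate on the other, i.e. (3R,4R,5S,9S,10R). The route is designed for exactly this configuration.

**Route**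

Step 1
Reactants: 1 pent-4-enal; 2 tert-butyl methacrylate
Product: 3 tert-butyl (2E)-2-methyl-6-oxohex-2-enoate
Conditions: Hoveyda–Grubbs II (3 mol%), 2 (5 equiv), CH2Cl2, 40 °C
Reagents that add atoms: none
Why: Olefin cross-metathesis of a terminal alkene with a methacrylate should give the trisubstituted enoate selectively as the (E) isomer, and the aldehyde is tolerated.

Step 2
Reactants: 4 hex-5-yn-1-ol
Product: 5 tert-butyl(hex-5-yn-1-yloxy)dimethylsilane
Conditions: TBSCl, imidazole, DMF, rt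
Reagents that add atoms: tert-butyldimethylsilyl chloride, CC(C)(C)[Si](C)(C)Cl
Why: Standard silyl ether formation on a primary alcohol.

Step 3
Reactants: 5 tert-butyl(hex-5-yn-1-yloxy)dimethylsilane
Product: 6 tert-butyl(hept-5-yn-1-yloxy)dimethylsilane
Conditions: n-BuLi, THF, −78 °C; MeI, −78 °C → rt
Reagents that add atoms: iodomethane, CI
Why: Deprotonation of the terminal alkyne and C-methylation of the acetylide (alkyne alkylation).

Step 4
Reactants: 6 tert-butyl(hept-5-yn-1-yloxy)dimethylsilane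
Product: 8 tert-butyl{[(5E)-6-iodohept-5-en-1-yl]oxy}dimethylsilane, via alkenylzirconocene chloride 7 (not isolated)
Conditions: Cp2Zr(H)Cl (2 equiv), THF, 45 °C; then I2, 0 °C
Reagents that add atoms: iodine, II
Why: Syn hydrozirconation, equilibrated with excess reagent so that Zr sits on the methyl-bearing carbon, followed by iodinolysis with retention should give the (E)-2-iodoalkene; the minor regioisomer is removed after step 5.

Step 5
Reactants: 8 tert-butyl{[(5E)-6-iodohept-5-en-1-yl]oxy}dimethylsilane; 9 2-[(E)-2-ethoxyethenyl]-4,4,5,5-tetramethyl-1,3,2-dioxaborolane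
Product: 10 tert-butyl{[(5E,7E)-8-ethoxy-6-methylocta-5,7-dien-1-yl]oxy}dimethylsilane
Conditions: Pd(PPh3)4 (5 mol%), aq. K3PO4, THF, 50 °C
Reagents that add atoms: none
Why: Suzuki–Miyaura coupling of an alkenyl iodide with an alkenylboronate proceeds with retention at both partners and so fixes the (5E,7E)-dienyl ether.

Step 6
Reactants: 3 tert-butyl (2E)-2-methyl-6-oxohex-2-enoate; 10 tert-butyl{[(5E,7E)-8-ethoxy-6-methylocta-5,7-dien-1-yl]oxy}dimethylsilane
Product: 12 tert-butyl (2E)-5-[(2R,3R)-3-{4-[(tert-butyldimethylsilyl)oxy]butyl}-6-hydroxy-4-methyl-3,6-dihydro-2H-pyran-2-yl]-2-methylpent-2-enoate (mixture of anomers), via ethyl acetal 11 (not isolated)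
Conditions: tridentate (Schiff base)Cr(III)Cl catalyst from 3-(1-adamantyl)-5-methylsalicylaldehyde and cis-1-amino-2-indanol (5 mol%, enantiomer chosen for the (2R,3R) ring carbons), 4 Å MS, neat, rt; then PPTS, THF/H2O, rt
Reagents that add atoms: water, O
Why: Catalytic enantioselective hetero-Diels–Alder reaction of a 1-alkoxydiene with an aldehyde, in which endo addition to the (E,E)-diene should set C8 and C9 cis on the ring under catalyst control and lock C10=C1 as Z in the ring, after which mild acid hydrolyses the allylic acetal to the lactol.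

Step 7
Reactants: 13 benzyl chloromethyl ether; 14 triphenylphosphine
Product: 15 [(benzyloxy)methyl]triphenylphosphonium chloride
Conditions: PhMe, rt → 50 °C
Reagents that add atoms: none
Why: SN2 quaternisation of the phosphine by the reactive α-chloro ether.

Step 8
Reactants: 12 lactol from step 6; 15 [(benzyloxy)methyl]triphenylphosphonium chloride
Product: 17 tert-butyl (2E,6R,7R,8Z,10E)-11-(benzyloxy)-7-{4-[(tert-butyldimethylsilyl)oxy]butyl}-6-hydroxy-2,8-dimethylundeca-2,8,10-trienoate, via phosphorus ylide 16 (not isolated)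
Conditions: 15 (3 equiv), KHMDS (2.9 equiv), THF, −78 °C; then 12, −78 → 0 °C; (10E) isomer separated on Et3N-deactivated silica
Reagents that add atoms: none
Why: Wittig alkoxymethylenation of the lactol through its open hydroxy-enal form keeps the ring-derived (Z) alkene and should form the enol ether as an E/Z mixture, of which only the (10E) isomer is carried on because only it can reach the s-cis diene.

Step 9
Reactants: 17 dienyl ether alcohol from step 8
Product: 18 tert-butyl (2E,6R,7R,8Z,10E)-11-(benzyloxy)-6-[(tert-butyldimethylsilyl)oxy]-7-{4-[(tert-butyldimethylsilyl)oxy]butyl}-2,8-dimethylundeca-2,8,10-trienoate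
Conditions: TBSCl, imidazole, DMAP, DMF, 40 °C
Reagents that add atoms: tert-butyldimethylsilyl chloride, CC(C)(C)[Si](C)(C)Cl
Why: Silylation under basic conditions protects the C8 alcohol without touching the acid-sensitive dienyl ether.

Step 10
Reactants: 18 triene from step 9
Product: 19 tert-butyl (1R,2S,4aS,5R,6R,8aS)-2-(benzyloxy)-6-[(tert-butyldimethylsilyl)oxy]-5-{4-[(tert-butyldimethylsilyl)oxy]butyl}-1,4a-dimethyl-1,2,4a,5,6,7,8,8a-octahydronaphthalene-1-carboxylate
Conditions: PhMe (0.01 M), BHT, i-Pr2NEt (trace), 160 °C, sealed tube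
Reagents that add atoms: none
Why: Thermal, concerted but asynchronous intramolecular Diels–Alder reaction of a 1,7,9-decatriene with normal electron demand (the C3 alkoxy group makes C10 the nucleophilic diene terminus, matched with the enoate β-carbon C5); the closest known type is the intramolecular Diels–Alder reaction of (Z)-dienes that gives cis-fused octalins under allylic-strain control. Ring A (C10–C1=C2–C3–C4–C5) is closed by the [4+2] cycloaddition itself, which forms C5–C10 and C3–C4, and ring B (C5–C6–C7–C8–C9–C10) is closed at the same time by the four-carbon tether in a chair-like array (fused mode). Because C9 is the inside (Z) substituent of the diene terminus C10, only the cis-fused transition state is geometrically possible, which sets H5 and the C10 methyl cis and places the ester endo; the (E)-enoate then puts the C4 carboxylate cis to H5 by suprafacial addition, and the (E)-enol ether defines C3, which is erased in step 12. The face is set by C9: A(1,3) strain against the C2–H vinyl unit holds C9–H near the diene plane, so the tether carbon C8 leads the dienophile to one face while the side chain lies equatorial and anti to the forming C5–C10 bond and the C8 silyloxy group is equatorial too, which should give the side chain cis to the C10 methyl. The step needs π-facial selectivity and a cycloaddition faster than the [1,5]-hydrogen shift of the (Z)-diene; the in-plane C9–H is misaligned for that shift and the alkoxy donor lowers the temperature required.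

Step 11
Reactants: 19 cycloadduct from step 10
Product: 20 tert-butyl (1R,2S,4aS,5R,6R,8aS)-6-[(tert-butyldimethylsilyl)oxy]-5-{4-[(tert-butyldimethylsilyl)oxy]butyl}-2-hydroxy-1,4a-dimethyldecahydronaphthalene-1-carboxylate
Conditions: H2 (1 atm), 10% Pd/C, EtOAc, rt
Reagents that add atoms: none
Why: Heterogeneous hydrogenation should saturate the cis-disubstituted C1=C2 alkene and hydrogenolyse the benzyl ether in one operation, the neopentyl C3–O bond resisting allylic cleavage.

Step 12
Reactants: 20 alcohol from step 11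
Product: 21 tert-butyl (1R,4aS,5R,6R,8aS)-6-[(tert-butyldimethylsilyl)oxy]-5-{4-[(tert-butyldimethylsilyl)oxy]butyl}-1,4a-dimethyl-2-oxodecahydronaphthalene-1-carboxylate
Conditions: Dess–Martin periodinane, pyridine, CH2Cl2, rt
Reagents that add atoms: none
Why: Dess–Martin oxidation of the hindered secondary alcohol gives the C3 ketone under neutral conditions that spare the β-keto ester and the silyl ethers.

Step 13
Reactants: 21 ketone from step 12
Product: 22 tert-butyl (1R,2R,4aS,5R,6R,8aS)-6-[(tert-butyldimethylsilyl)oxy]-5-{4-[(tert-butyldimethylsilyl)oxy]butyl}-2-hydroxy-1,4a-dimethyldecahydronaphthalene-1-carboxylate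
Conditions: NaBH4, MeOH, −20 → 0 °C
Reagents that add atoms: none
Why: Hydride reduction with axial delivery to the ring-A chair from the face anti to the syn-axial C4 methyl and C10–C9 bond, as with 3-oxo-4,4-disubstituted terpenoid A rings, should give the equatorial 3-alcohol trans to the ester, which is the target configuration.

Step 14
Reactants: 22 alcohol from step 13
Product: 23 tert-butyl (1R,2R,4aS,5R,6R,8aS)-2-acetoxy-6-[(tert-butyldimethylsilyl)oxy]-5-{4-[(tert-butyldimethylsilyl)oxy]butyl}-1,4a-dimethyldecahydronaphthalene-1-carboxylate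
Conditions: Ac2O, pyridine, DMAP, CH2Cl2, rt
Reagents that add atoms: acetic anhydride, CC(=O)OC(C)=O
Why: DMAP-catalysed acylation of the hindered secondary alcohol.

Step 15
Reactants: 23 acetate from step 14
Product: 24 tert-butyl (1R,2R,4aS,5R,6R,8aS)-2-acetoxy-6-hydroxy-5-(4-hydroxybutyl)-1,4a-dimethyldecahydronaphthalene-1-carboxylate
Conditions: HF·pyridine, pyridine/THF, 0 °C → rt
Reagents that add atoms: none
Why: Fluoride-mediated desilylation removes both silyl ethers while the acetate and the tert-butyl ester are stable to these non-basic conditions.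

Step 16
Reactants: 24 diol from step 15
Product: 25 tert-butyl (1R,2R,4aS,5R,8aS)-2-acetoxy-1,4a-dimethyl-6-oxo-5-(4-oxobutyl)decahydronaphthalene-1-carboxylate
Conditions: Dess–Martin periodinane (3 equiv), pyridine, CH2Cl2, rt
Reagents that add atoms: none
Why: Dess–Martin oxidation converts the primary alcohol into the aldehyde and the C8 alcohol into the ketone without base, so the C9 centre next to the new ketone is kept.

Step 17
Reactants: 25 keto-aldehyde from step 16
Product: 26 tert-butyl (1R,2R,4aS,5R,8aS)-2-acetoxy-5-(3-formylbut-3-en-1-yl)-1,4a-dimethyl-6-oxodecahydronaphthalene-1-carboxylate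
Conditions: 37% aq. HCHO, pyrrolidine (10 mol%), propionic acid (10 mol%), i-PrOH, 45 °C
Reagents that add atoms: formaldehyde, C=O
Why: Organocatalytic α-methylenation of the aldehyde (enamine Mannich condensation with formaldehyde, then elimination) is selective for the aldehyde because the hindered C8 ketone does not form an enamine.

Step 18
Reactants: 26 keto-enal from step 17
Product: 27 tert-butyl (1R,2R,4aR,5S,8aS)-2-acetoxy-1,4a-dimethyl-6-methylidene-5-(3-methylidenepent-4-en-1-yl)decahydronaphthalene-1-carboxylate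
Conditions: Zn, CH2Br2, TiCl4 (pre-formed reagent, excess), THF/CH2Cl2, 0 °C → rt
Reagents that add atoms: dibromomethane, BrCBr
Why: Takai–Lombardo methylenation should convert both the enal and the C8 ketone into C=CH2 under non-basic conditions, so the C9 centre, the acetate and the ester are kept.

Step 19
Reactants: 27 tert-butyl ester from step 18
Product: 29 (1R,2R,4aR,5S,8aS)-2-acetoxy-1,4a-dimethyl-6-methylidene-5-(3-methylidenepent-4-en-1-yl)decahydronaphthalene-1-carboxylic acid (target), via trimethylsilyl ester 28 (not isolated)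
Conditions: TMSOTf, 2,6-lutidine, CH2Cl2, 0 °C; then pH 4 buffer
Reagents that add atoms: none
Why: Silyl triflate-mediated tert-butyl ester cleavage (loss of the tert-butyl cation as isobutene) needs no attack at the hindered neopentyl carbonyl and, being buffered, should spare the acetate and the acid-sensitive diene, and aqueous work-up frees the acid.

**Compound list**

1 | pent-4-enal | C=CCCC=O | starting material
2 | tert-butyl methacrylate | C=C(C)C(=O)OC(C)(C)C | starting material
3 | tert-butyl (2E)-2-methyl-6-oxohex-2-enoate | O=CCC/C=C(\C)C(=O)OC(C)(C)C | intermediate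
4 | hex-5-yn-1-ol | C#CCCCCO | starting material
5 | tert-butyl(hex-5-yn-1-yloxy)dimethylsilane | C#CCCCCO[Si](C)(C)C(C)(C)C | intermediate
6 | tert-butyl(hept-5-yn-1-yloxy)dimethylsilane | CC#CCCCCO[Si](C)(C)C(C)(C)C | intermediate
7 | chlorido{(2E)-7-[(tert-butyldimethylsilyl)oxy]hept-2-en-2-yl}bis(cyclopentadienyl)zirconium | C/C(=C\CCCCO[Si](C)(C)C(C)(C)C)[Zr](Cl)(C1C=CC=C1)C1C=CC=C1 | intermediate
8 | tert-butyl{[(5E)-6-iodohept-5-en-1-yl]oxy}dimethylsilane | C/C(I)=C\CCCCO[Si](C)(C)C(C)(C)C | intermediate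
9 | 2-[(E)-2-ethoxyethenyl]-4,4,5,5-tetramethyl-1,3,2-dioxaborolane | CCO/C=C/B1OC(C)(C)C(C)(C)O1 | starting material
10 | tert-butyl{[(5E,7E)-8-ethoxy-6-methylocta-5,7-dien-1-yl]oxy}dimethylsilane | CCO/C=C/C(C)=C/CCCCO[Si](C)(C)C(C)(C)C | intermediate
11 | tert-butyl (2E)-5-[(2R,3R,6R)-3-{4-[(tert-butyldimethylsilyl)oxy]butyl}-6-ethoxy-4-methyl-3,6-dihydro-2H-pyran-2-yl]-2-methylpent-2-enoate | CCO[C@H]1C=C(C)[C@@H](CCCCO[Si](C)(C)C(C)(C)C)[C@@H](CC/C=C(\C)C(=O)OC(C)(C)C)O1 | intermediate
12 | tert-butyl (2E)-5-[(2R,3R)-3-{4-[(tert-butyldimethylsilyl)oxy]butyl}-6-hydroxy-4-methyl-3,6-dihydro-2H-pyran-2-yl]-2-methylpent-2-enoate (anomers) | OC1C=C(C)[C@@H](CCCCO[Si](C)(C)C(C)(C)C)[C@@H](CC/C=C(\C)C(=O)OC(C)(C)C)O1 | intermediate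
13 | benzyl chloromethyl ether | ClCOCc1ccccc1 | starting material
14 | triphenylphosphine | c1ccc(cc1)P(c1ccccc1)c1ccccc1 | starting material
15 | [(benzyloxy)methyl]triphenylphosphonium chloride | [Cl-].c1ccccc1COC[P+](c1ccccc1)(c1ccccc1)c1ccccc1 | intermediate
16 | [(benzyloxy)methylidene]triphenylphosphorane | c1ccccc1COC=P(c1ccccc1)(c1ccccc1)c1ccccc1 | intermediate
17 | tert-butyl (2E,6R,7R,8Z,10E)-11-(benzyloxy)-7-{4-[(tert-butyldimethylsilyl)oxy]butyl}-6-hydroxy-2,8-dimethylundeca-2,8,10-trienoate | c1ccccc1CO/C=C/C=C(C)\[C@@H](CCCCO[Si](C)(C)C(C)(C)C)[C@H](O)CC/C=C(\C)C(=O)OC(C)(C)C | intermediate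
18 | tert-butyl (2E,6R,7R,8Z,10E)-11-(benzyloxy)-6-[(tert-butyldimethylsilyl)oxy]-7-{4-[(tert-butyldimethylsilyl)oxy]butyl}-2,8-dimethylundeca-2,8,10-trienoate | c1ccccc1CO/C=C/C=C(C)\[C@@H](CCCCO[Si](C)(C)C(C)(C)C)[C@H](O[Si](C)(C)C(C)(C)C)CC/C=C(\C)C(=O)OC(C)(C)C | intermediate
19 | tert-butyl (1R,2S,4aS,5R,6R,8aS)-2-(benzyloxy)-6-[(tert-butyldimethylsilyl)oxy]-5-{4-[(tert-butyldimethylsilyl)oxy]butyl}-1,4a-dimethyl-1,2,4a,5,6,7,8,8a-octahydronaphthalene-1-carboxylate | CC(C)(C)[Si](C)(C)OCCCC[C@H]1[C@H](O[Si](C)(C)C(C)(C)C)CC[C@H]2[C@]1(C)C=C[C@H](OCc3ccccc3)[C@]2(C)C(=O)OC(C)(C)C | intermediate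
20 | tert-butyl (1R,2S,4aS,5R,6R,8aS)-6-[(tert-butyldimethylsilyl)oxy]-5-{4-[(tert-butyldimethylsilyl)oxy]butyl}-2-hydroxy-1,4a-dimethyldecahydronaphthalene-1-carboxylate | CC(C)(C)[Si](C)(C)OCCCC[C@H]1[C@H](O[Si](C)(C)C(C)(C)C)CC[C@H]2[C@]1(C)CC[C@H](O)[C@]2(C)C(=O)OC(C)(C)C | intermediate
21 | tert-butyl (1R,4aS,5R,6R,8aS)-6-[(tert-butyldimethylsilyl)oxy]-5-{4-[(tert-butyldimethylsilyl)oxy]butyl}-1,4a-dimethyl-2-oxodecahydronaphthalene-1-carboxylate | CC(C)(C)[Si](C)(C)OCCCC[C@H]1[C@H](O[Si](C)(C)C(C)(C)C)CC[C@H]2[C@]1(C)CCC(=O)[C@]2(C)C(=O)OC(C)(C)C | intermediate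
22 | tert-butyl (1R,2R,4aS,5R,6R,8aS)-6-[(tert-butyldimethylsilyl)oxy]-5-{4-[(tert-butyldimethylsilyl)oxy]butyl}-2-hydroxy-1,4a-dimethyldecahydronaphthalene-1-carboxylate | CC(C)(C)[Si](C)(C)OCCCC[C@H]1[C@H](O[Si](C)(C)C(C)(C)C)CC[C@H]2[C@]1(C)CC[C@@H](O)[C@]2(C)C(=O)OC(C)(C)C | intermediate
23 | tert-butyl (1R,2R,4aS,5R,6R,8aS)-2-acetoxy-6-[(tert-butyldimethylsilyl)oxy]-5-{4-[(tert-butyldimethylsilyl)oxy]butyl}-1,4a-dimethyldecahydronaphthalene-1-carboxylate | CC(C)(C)[Si](C)(C)OCCCC[C@H]1[C@H](O[Si](C)(C)C(C)(C)C)CC[C@H]2[C@]1(C)CC[C@@H](OC(C)=O)[C@]2(C)C(=O)OC(C)(C)C | intermediate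
24 | tert-butyl (1R,2R,4aS,5R,6R,8aS)-2-acetoxy-6-hydroxy-5-(4-hydroxybutyl)-1,4a-dimethyldecahydronaphthalene-1-carboxylate | OCCCC[C@H]1[C@H](O)CC[C@H]2[C@]1(C)CC[C@@H](OC(C)=O)[C@]2(C)C(=O)OC(C)(C)C | intermediate
25 | tert-butyl (1R,2R,4aS,5R,8aS)-2-acetoxy-1,4a-dimethyl-6-oxo-5-(4-oxobutyl)decahydronaphthalene-1-carboxylate | O=CCCC[C@H]1C(=O)CC[C@H]2[C@]1(C)CC[C@@H](OC(C)=O)[C@]2(C)C(=O)OC(C)(C)C | intermediate
26 | tert-butyl (1R,2R,4aS,5R,8aS)-2-acetoxy-5-(3-formylbut-3-en-1-yl)-1,4a-dimethyl-6-oxodecahydronaphthalene-1-carboxylate | C=C(C=O)CC[C@H]1C(=O)CC[C@H]2[C@]1(C)CC[C@@H](OC(C)=O)[C@]2(C)C(=O)OC(C)(C)C | intermediate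
27 | tert-butyl (1R,2R,4aR,5S,8aS)-2-acetoxy-1,4a-dimethyl-6-methylidene-5-(3-methylidenepent-4-en-1-yl)decahydronaphthalene-1-carboxylate | C=CC(=C)CC[C@H]1C(=C)CC[C@H]2[C@]1(C)CC[C@@H](OC(C)=O)[C@]2(C)C(=O)OC(C)(C)C | intermediate
28 | trimethylsilyl (1R,2R,4aR,5S,8aS)-2-acetoxy-1,4a-dimethyl-6-methylidene-5-(3-methylidenepent-4-en-1-yl)decahydronaphthalene-1-carboxylate | C=CC(=C)CC[C@H]1C(=C)CC[C@H]2[C@]1(C)CC[C@@H](OC(C)=O)[C@]2(C)C(=O)O[Si](C)(C)C | intermediate
29 | (1R,2R,4aR,5S,8aS)-2-acetoxy-1,4a-dimethyl-6-methylidene-5-(3-methylidenepent-4-en-1-yl)decahydronaphthalene-1-carboxylic acid | C=CC(=C)CC[C@H]1C(=C)CC[C@H]2[C@]1(C)CC[C@@H](OC(C)=O)[C@]2(C)C(=O)O | target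

**Step count and risks**

Total: 19 steps. Longest linear sequence: 17 steps (from 4: steps 2–6 and 8–19).

Most likely to fail:

1. Step 10. The cycloaddition, which makes two quaternary carbons, may be too slow at temperatures the (Z)-dienyl ether tolerates, so that [1,5]-hydrogen shift or geometric isomerisation of the diene, or thermal loss of isobutene from the ester, competes. The fallback raises the dienophile to the aldehyde oxidation level and sets out from 18. DIBAL-H (CH2Cl2, −78 → 0 °C) should reduce the enoate to the allylic alcohol F1, and MnO2 should then give the (E)-2-methyl-enal F2. This more reactive trienal should cyclise through the same (Z)-diene-enforced cis-fused transition state at 80–110 °C to the cycloadduct aldehyde F3. Pinnick oxidation (NaClO2, NaH2PO4, 2-methyl-2-butene) gives the carboxylic acid F4, and O-alkylation with N,N-dimethylformamide di-tert-butyl acetal (PhMe, 80 °C) comes back to 19.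

2. Step 8. Poor control of the enol ether geometry (the (10Z) isomer cannot cyclise) and base-induced isomerisation of the open (Z)-enal before olefination would erode the supply of 17. The fallback builds the enol ether by stereoretentive C–O coupling and sets out from 12. Takai iodo-olefination (CHI3, CrCl2, THF/dioxane) should give the (E)-dienyl iodide F5, and silylation (TBSCl, imidazole) its silyl ether F6. Copper-catalysed coupling with benzyl alcohol (CuI, 3,4,7,8-tetramethyl-1,10-phenanthroline, Cs2CO3, PhMe, 80 °C) comes back to 18.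

3. Step 6. The mono-oxygenated diene may add too slowly to the unactivated aldehyde, or the endo and enantioselectivity may be eroded. The fallback replaces catalyst control by an auxiliary and sets out from 3.
   - Evans syn-aldol (Bu2BOTf, i-Pr2NEt, CH2Cl2, −78 °C) with the N-acyl oxazolidinone F7, made from commercial 6-[(tert-butyldimethylsilyl)oxy]hexanoic acid and (S)-4-benzyloxazolidin-2-one (PivCl, Et3N; lithiated oxazolidinone), should give the aldol adduct F8.
   - Transamination (MeONHMe·HCl, AlMe3) gives the Weinreb amide F9, and MeMgBr the methyl ketone F10.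
   - Esterification with diethylphosphonoacetic acid (DCC, DMAP) gives the phosphonoacetate F11, and intramolecular Horner–Wadsworth–Emmons closure (LiCl, DBU, MeCN) the unsaturated lactone F12, whose ring again fixes the (Z) alkene.
   - DIBAL-H (1.1 equiv, CH2Cl2, −78 °C) comes back to 12.

Further compounds
F1 | step 10 | (2E,6R,7R,8Z,10E)-11-(benzyloxy)-6-[(tert-butyldimethylsilyl)oxy]-7-{4-[(tert-butyldimethylsilyl)oxy]butyl}-2,8-dimethylundeca-2,8,10-trien-1-ol | c1ccccc1CO/C=C/C=C(C)\[C@@H](CCCCO[Si](C)(C)C(C)(C)C)[C@H](O[Si](C)(C)C(C)(C)C)CC/C=C(\C)CO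
F2 | step 10 | (2E,6R,7R,8Z,10E)-11-(benzyloxy)-6-[(tert-butyldimethylsilyl)oxy]-7-{4-[(tert-butyldimethylsilyl)oxy]butyl}-2,8-dimethylundeca-2,8,10-trienal | c1ccccc1CO/C=C/C=C(C)\[C@@H](CCCCO[Si](C)(C)C(C)(C)C)[C@H](O[Si](C)(C)C(C)(C)C)CC/C=C(\C)C=O
F3 | step 10 | (1R,2S,4aS,5R,6R,8aS)-2-(benzyloxy)-6-[(tert-butyldimethylsilyl)oxy]-5-{4-[(tert-butyldimethylsilyl)oxy]butyl}-1,4a-dimethyl-1,2,4a,5,6,7,8,8a-octahydronaphthalene-1-carbaldehyde | CC(C)(C)[Si](C)(C)OCCCC[C@H]1[C@H](O[Si](C)(C)C(C)(C)C)CC[C@H]2[C@]1(C)C=C[C@H](OCc3ccccc3)[C@]2(C)C=O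
F4 | step 10 | (1R,2S,4aS,5R,6R,8aS)-2-(benzyloxy)-6-[(tert-butyldimethylsilyl)oxy]-5-{4-[(tert-butyldimethylsilyl)oxy]butyl}-1,4a-dimethyl-1,2,4a,5,6,7,8,8a-octahydronaphthalene-1-carboxylic acid | CC(C)(C)[Si](C)(C)OCCCC[C@H]1[C@H](O[Si](C)(C)C(C)(C)C)CC[C@H]2[C@]1(C)C=C[C@H](OCc3ccccc3)[C@]2(C)C(=O)O
F5 | step 8 | tert-butyl (2E,6R,7R,8Z,10E)-7-{4-[(tert-butyldimethylsilyl)oxy]butyl}-6-hydroxy-11-iodo-2,8-dimethylundeca-2,8,10-trienoate | I/C=C/C=C(C)\[C@@H](CCCCO[Si](C)(C)C(C)(C)C)[C@H](O)CC/C=C(\C)C(=O)OC(C)(C)C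
F6 | step 8 | tert-butyl (2E,6R,7R,8Z,10E)-6-[(tert-butyldimethylsilyl)oxy]-7-{4-[(tert-butyldimethylsilyl)oxy]butyl}-11-iodo-2,8-dimethylundeca-2,8,10-trienoate | I/C=C/C=C(C)\[C@@H](CCCCO[Si](C)(C)C(C)(C)C)[C@H](O[Si](C)(C)C(C)(C)C)CC/C=C(\C)C(=O)OC(C)(C)C
F7 | step 6 | (4S)-4-benzyl-3-{6-[(tert-butyldimethylsilyl)oxy]hexanoyl}-1,3-oxazolidin-2-one | O=C(CCCCCO[Si](C)(C)C(C)(C)C)N1[C@@H](Cc2ccccc2)COC1=O
F8 | step 6 | tert-butyl (2E,6R,7S)-7-{[(4S)-4-benzyl-2-oxo-1,3-oxazolidin-3-yl]carbonyl}-11-[(tert-butyldimethylsilyl)oxy]-6-hydroxy-2-methylundec-2-enoate | O=C([C@@H](CCCCO[Si](C)(C)C(C)(C)C)[C@H](O)CC/C=C(\C)C(=O)OC(C)(C)C)N1[C@@H](Cc2ccccc2)COC1=O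
F9 | step 6 | tert-butyl (2E,6R,7S)-11-[(tert-butyldimethylsilyl)oxy]-6-hydroxy-7-[methoxy(methyl)carbamoyl]-2-methylundec-2-enoate | CON(C)C(=O)[C@@H](CCCCO[Si](C)(C)C(C)(C)C)[C@H](O)CC/C=C(\C)C(=O)OC(C)(C)C
F10 | step 6 | tert-butyl (2E,6R,7S)-7-acetyl-11-[(tert-butyldimethylsilyl)oxy]-6-hydroxy-2-methylundec-2-enoate | CC(=O)[C@@H](CCCCO[Si](C)(C)C(C)(C)C)[C@H](O)CC/C=C(\C)C(=O)OC(C)(C)C
F11 | step 6 | tert-butyl (2E,6R,7S)-7-acetyl-11-[(tert-butyldimethylsilyl)oxy]-6-{[(diethoxyphosphoryl)acetyl]oxy}-2-methylundec-2-enoate | CC(=O)[C@@H](CCCCO[Si](C)(C)C(C)(C)C)[C@H](OC(=O)CP(=O)(OCC)OCC)CC/C=C(\C)C(=O)OC(C)(C)C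
F12 | step 6 | tert-butyl (2E)-5-[(2R,3R)-3-{4-[(tert-butyldimethylsilyl)oxy]butyl}-4-methyl-6-oxo-3,6-dihydro-2H-pyran-2-yl]-2-methylpent-2-enoate | O=C1C=C(C)[C@@H](CCCCO[Si](C)(C)C(C)(C)C)[C@@H](CC/C=C(\C)C(=O)OC(C)(C)C)O1
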